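**Plan**

- Labels: chroman atoms are O1 and C2 to C8a; the bicyclo[3.1.1]heptane carbons carry primed pinane numbers (C2' = C2, C6' = the CMe2 bridge, C7' = the other one-carbon bridge).
- Retrosynthesis cuts first the two aryl–carbonyl bonds (C8–CHO, C6–COCH2CHMe2). After a carbonyl is placed on C7', it cuts the cyclobutane bonds C1'–C6' and C5'–C7' together, then O1–C2 with the CH2–CO2 bond, and last the side-chain C=CH2 and C=C bonds.
- Enabling feature: the four-membered ring C1'–C6'–C5'–C7' bridges the six-membered ring C1'–C2'–C3'–C4'–C5'–C7' that holds the spiro atom C2 = C2'. Taking both bridges away leaves a 2,2-disubstituted chroman with an acetic acid arm and a 4-methylpent-3-enyl arm on C2.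
- Forward: the chain is joined to the arene by aldol condensation and the pyran ring closes by Pd(OCOCF3)2-catalysed oxycarbonylation. The carbocycle and the cyclobutanone then close in one ketene–alkene [2+2] event, C7' is deoxygenated, and C6 is acylated and C8 formylated.
- Stereochemistry: C2 comes from the Pd(OCOCF3)2/(R,R)-Bn-BOXAX catalyst; C1' and C5' are set relative to C2 in the cycloaddition.

Key step: step 7

Assumption: the (R,R)-Bn-BOXAX ligand is taken to deliver the (2R)-chroman in step 5; should the facial sense be opposite, the enantiomeric ligand is used and nothing else changes.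
Assumption: the Weinreb amide N-methoxy-N,3-dimethylbutanamide used in step 9 is treated as a purchased reagent.

**Route**

Step 1
Reactants: 1 2,4,6-trihydroxybenzaldehyde
Product: 2 2-hydroxy-4,6-bis(methoxymethoxy)benzaldehyde
Conditions: MOMCl (2.2 equiv), i-Pr2NEt (2.5 equiv), CH2Cl2, 0 °C to rt
Reagents that add atoms: chloromethyl methyl ether, COCCl
Why: O-alkylation with the α-chloro ether (MOM protection) should take the 4-hydroxyl and one of the two equivalent ortho hydroxyls, because the remaining hydroxyl is held in a hydrogen bond to the formyl group and is the least nucleophilic.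

Step 2
Reactants: 2 2-hydroxy-4,6-bis(methoxymethoxy)benzaldehyde; 3 6-methylhept-5-en-2-one
Product: 4 (E)-1-[2-hydroxy-4,6-bis(methoxymethoxy)phenyl]-7-methylocta-1,6-dien-3-one
Conditions: 3 (3 equiv), KOH (3 equiv, 40% aq.), EtOH, rt to 45 °C; then cold 1 M HCl to pH 5
Reagents that add atoms: none
Why: Claisen–Schmidt condensation, in which reversible hydroxide conditions bring the methyl side of the ketone onto the non-enolisable aldehyde and E1cB loss of water gives the E-enone, while the phenoxide form keeps the ortho oxygen from cyclising onto the product.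

Step 3
Reactants: 4 (E)-1-[2-hydroxy-4,6-bis(methoxymethoxy)phenyl]-7-methylocta-1,6-dien-3-one
Product: 5 1-[2-hydroxy-4,6-bis(methoxymethoxy)phenyl]-7-methyloct-6-en-3-one
Conditions: H2 (1 atm), RhCl(PPh3)3 (5 mol%), benzene/EtOH 1:1, rt
Reagents that add atoms: none
Why: Chemoselective homogeneous hydrogenation, in which RhCl(PPh3)3 reduces the 1,2-disubstituted conjugated alkene much faster than the trisubstituted one (the selectivity used to make prenylated dihydrochalcones from chalcones) and leaves ketone, phenol and acetals alone.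

Step 4
Reactants: 5 1-[2-hydroxy-4,6-bis(methoxymethoxy)phenyl]-7-methyloct-6-en-3-one
Product: 6 3,5-bis(methoxymethoxy)-2-(7-methyl-3-methylideneoct-6-enyl)phenol
Conditions: Ph3PCH3Br (3.2 equiv), KOtBu (3 equiv), THF, 0 °C to rt; then H2O
Reagents that add atoms: methyltriphenylphosphonium bromide, C[P+](c1ccccc1)(c1ccccc1)c1ccccc1.[Br-]
Why: Wittig methylenation of an unhindered dialkyl ketone with the non-stabilised ylide, one equivalent of base being taken up by the phenol, whose phenoxide does not react with the ylide.

Step 5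
Reactants: 6 3,5-bis(methoxymethoxy)-2-(7-methyl-3-methylideneoct-6-enyl)phenol
Product: 7 methyl 2-[(2R)-5,7-bis(methoxymethoxy)-2-(4-methylpent-3-enyl)chroman-2-yl]acetate
Conditions: Pd(OCOCF3)2 (5 mol%), (R,R)-Bn-BOXAX [2,2'-bis((4R)-4-benzyl-4,5-dihydrooxazol-2-yl)-1,1'-binaphthyl] (20 mol%), p-benzoquinone (4 equiv), CO (1 atm), MeOH, rt
Reagents that add atoms: carbon monoxide, [C-]#[O+]; methanol, CO
Why: Enantioselective Wacker-type oxycarbonylation, in which the phenol adds 6-exo to the 1,1-disubstituted alkene on divalent palladium to give an alkylpalladium without β-hydrogen that inserts CO and is cleaved by methanol, benzoquinone returning zerovalent palladium to the divalent state and the chiral ligand choosing the alkene face that sets C2.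

Step 6
Reactants: 7 methyl 2-[(2R)-5,7-bis(methoxymethoxy)-2-(4-methylpent-3-enyl)chroman-2-yl]acetate
Product: 8 2-[(2R)-5,7-bis(methoxymethoxy)-2-(4-methylpent-3-enyl)chroman-2-yl]acetic acid
Conditions: LiOH·H2O (5 equiv), THF/MeOH/H2O 3:1:1, 40 °C; then 1 M HCl to pH 4 at 0 °C
Reagents that add atoms: lithium hydroxide monohydrate, [Li+].[OH-].O
Why: Ester saponification by acyl–oxygen cleavage, which cannot touch the fully substituted C2, while the short cold acidification is tolerated by the MOM acetals.

Step 7
Reactants: 8 2-[(2R)-5,7-bis(methoxymethoxy)-2-(4-methylpent-3-enyl)chroman-2-yl]acetic acid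
Product: 11 (2R,1'R,5'R)-5,7-bis(methoxymethoxy)-6',6'-dimethylspiro[chromane-2,2'-bicyclo[3.1.1]heptan]-7'-one, via acyloxypyridinium salt 9 (not isolated), via ketene 10 (not isolated)
Conditions: 2-chloro-1-methylpyridinium iodide (3 equiv), Et3N (8 equiv), MeCN, reflux; 8 added over 10 h by syringe pump (final 0.005 M)
Reagents that add atoms: 2-chloro-1-methylpyridinium iodide, C[n+]1ccccc1Cl.[I-] (its atoms are carried only by intermediate 9)
Why: Et3N converts the activated ester 9 into aldoketene 10, whose electrophilic carbonyl carbon C7' is attacked by the less substituted alkene carbon C5' while positive charge builds on the tertiary carbon C6', which then bonds to the ketene α-carbon C1' in an asynchronous, thermally allowed ketene–alkene [2+2] cycloaddition. The closest known reaction type is the intramolecular cycloaddition of ketenes tethered by three atoms to a 2-methylprop-1-enyl group, which gives 7,7-dimethylbicyclo[3.1.1]heptan-6-ones. The six-membered carbocycle (C1', C2', C3', C4', C5', C7') closes first through the C7'–C5' bond with the ketene C=C inside the ring, and the cyclobutanone (C1', C7', C5', C6') closes second through the C1'–C6' bond across that ring; this bridged mode is preferred over the fused bicyclo[3.2.0] mode because the carbonyl carbon must bond to the alkene carbon that leaves the better-stabilised cation. C1' and C5' are new: their mutual relationship is fixed by the two one-carbon bridges, and their configuration relative to C2 depends on which chair-like arrangement of the forming six-membered ring is used, the one with the chroman C3 methylene pseudo-equatorial and O1 pseudo-axial placing the CMe2 bridge anti to O1 as in the target. The step therefore needs diastereofacial selectivity, for which only a modest bias (the larger CH2 branch equatorial) can be claimed, so two cyclobutanones separable by chromatography are anticipated, and an NOE between the C6' methyl group lying over the carbocycle and the C3 hydrogens should identify the wanted isomer. Slow addition at high dilution and the geminal substitution at C2 are relied on to keep cyclisation ahead of ketene dimerisation, and acylation of the arene at C8 is excluded because it would put an aromatic carbon at a bridgehead.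

Step 8
Reactants: 11 (2R,1'R,5'R)-5,7-bis(methoxymethoxy)-6',6'-dimethylspiro[chromane-2,2'-bicyclo[3.1.1]heptan]-7'-one
Product: 13 (2R,1'R,5'S)-5,7-bis(methoxymethoxy)-6',6'-dimethylspiro[chromane-2,2'-bicyclo[3.1.1]heptane], via hydrazone 12 (not isolated)
Conditions: N2H4·H2O (10 equiv), KOH (6 equiv), diethylene glycol, 130 °C, then 200 °C with removal of water
Reagents that add atoms: hydrazine hydrate, NN.O (its nitrogen is carried only by intermediate 12)
Why: Wolff–Kishner reduction, the established way from 7,7-dimethylbicyclo[3.1.1]heptan-6-ones to pinanes, which should be safe here because the bridgehead C1' cannot enolise (so neither epimerisation nor β-elimination of the aryloxide can begin) and MOM acetals and the aryl ether withstand hot alkali.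

Step 9
Reactants: 13 (2R,1'R,5'S)-5,7-bis(methoxymethoxy)-6',6'-dimethylspiro[chromane-2,2'-bicyclo[3.1.1]heptane]; 14 N-methoxy-N,3-dimethylbutanamide
Product: 17 1-[(2R,1'R,5'S)-5,7-bis(methoxymethoxy)-6',6'-dimethylspiro[chromane-2,2'-bicyclo[3.1.1]heptan]-6-yl]-3-methylbutan-1-one, via aryllithium 15 (not isolated), via lithium hemiaminal 16 (not isolated)
Conditions: n-BuLi (1.3 equiv), THF, 0 °C, 1 h; then 14 (1.5 equiv), −78 °C to 0 °C; then H2O
Reagents that add atoms: n-butyllithium, [Li]CCCC (its lithium is carried only by intermediates 15 and 16)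
Why: Directed ortho-lithiation followed by Weinreb ketone synthesis, C6 being flanked by two chelating OMOM groups whereas C8 has only one and the hindered tertiary-alkyl ether oxygen, and the chelated adduct 16 releasing the ketone only on work-up so that no second addition occurs.

Step 10
Reactants: 17 1-[(2R,1'R,5'S)-5,7-bis(methoxymethoxy)-6',6'-dimethylspiro[chromane-2,2'-bicyclo[3.1.1]heptan]-6-yl]-3-methylbutan-1-one
Product: 18 1-[(2R,1'R,5'S)-5,7-dihydroxy-6',6'-dimethylspiro[chromane-2,2'-bicyclo[3.1.1]heptan]-6-yl]-3-methylbutan-1-one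
Conditions: conc. HCl (cat.), MeOH, 40 °C
Reagents that add atoms: none
Why: Acid-catalysed acetal exchange with methanol (MOM cleavage), which is fast for aryl MOM ethers ortho to a ketone and should be complete well before the tertiary aryl ether at C2, now deactivated by the acyl group, could ionise.

Step 11
Reactants: 18 1-[(2R,1'R,5'S)-5,7-dihydroxy-6',6'-dimethylspiro[chromane-2,2'-bicyclo[3.1.1]heptan]-6-yl]-3-methylbutan-1-one
Product: 20 euglobal G3 [(2R,1'R,5'S)-5,7-dihydroxy-6',6'-dimethyl-6-(3-methylbutanoyl)spiro[chromane-2,2'-bicyclo[3.1.1]heptane]-8-carbaldehyde], via chloro(methoxy)methyl arene 19 (not isolated)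
Conditions: Cl2CHOMe (2 equiv), TiCl4 (4 equiv), CH2Cl2, −78 °C to 0 °C; then ice/1 M HCl
Reagents that add atoms: dichloromethyl methyl ether, COC(Cl)Cl; water, O
Why: Rieche formylation, the standard electrophilic formylation of acylphloroglucinols, which can only strike C8 (the single free ring position, ortho to the 7-hydroxyl and O1) and whose low temperature is chosen to spare the spiro tertiary ether, hydrolysis of 19 on work-up giving the aldehyde.

**Compound list**

1 | 2,4,6-trihydroxybenzaldehyde | O=Cc1c(O)cc(O)cc1O | starting material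
2 | 2-hydroxy-4,6-bis(methoxymethoxy)benzaldehyde | O=Cc1c(O)cc(OCOC)cc1OCOC | intermediate
3 | 6-methylhept-5-en-2-one | CC(=O)CCC=C(C)C | starting material
4 | (E)-1-[2-hydroxy-4,6-bis(methoxymethoxy)phenyl]-7-methylocta-1,6-dien-3-one | COCOc1cc(O)c(/C=C/C(=O)CCC=C(C)C)c(OCOC)c1 | intermediate
5 | 1-[2-hydroxy-4,6-bis(methoxymethoxy)phenyl]-7-methyloct-6-en-3-one | COCOc1cc(O)c(CCC(=O)CCC=C(C)C)c(OCOC)c1 | intermediate
6 | 3,5-bis(methoxymethoxy)-2-(7-methyl-3-methylideneoct-6-enyl)phenol | COCOc1cc(O)c(CCC(=C)CCC=C(C)C)c(OCOC)c1 | intermediate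
7 | methyl 2-[(2R)-5,7-bis(methoxymethoxy)-2-(4-methylpent-3-enyl)chroman-2-yl]acetate | COCOc1cc2c(c(OCOC)c1)CC[C@@](CC(=O)OC)(CCC=C(C)C)O2 | intermediate
8 | 2-[(2R)-5,7-bis(methoxymethoxy)-2-(4-methylpent-3-enyl)chroman-2-yl]acetic acid | COCOc1cc2c(c(OCOC)c1)CC[C@@](CC(=O)O)(CCC=C(C)C)O2 | intermediate
9 | 2-({2-[(2R)-5,7-bis(methoxymethoxy)-2-(4-methylpent-3-enyl)chroman-2-yl]acetyl}oxy)-1-methylpyridinium iodide | COCOc1cc2c(c(OCOC)c1)CC[C@@](CC(=O)Oc1cccc[n+]1C)(CCC=C(C)C)O2.[I-] | intermediate
10 | 2-[(2R)-5,7-bis(methoxymethoxy)-2-(4-methylpent-3-enyl)chroman-2-yl]ethenone (ketene) | COCOc1cc2c(c(OCOC)c1)CC[C@@](C=C=O)(CCC=C(C)C)O2 | intermediate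
11 | (2R,1'R,5'R)-5,7-bis(methoxymethoxy)-6',6'-dimethylspiro[chromane-2,2'-bicyclo[3.1.1]heptan]-7'-one | COCOc1cc2c(c(OCOC)c1)CC[C@@]1(CC[C@H]3C(=O)[C@@H]1C3(C)C)O2 | intermediate
12 | (2R,1'S,5'R)-5,7-bis(methoxymethoxy)-6',6'-dimethylspiro[chromane-2,2'-bicyclo[3.1.1]heptan]-7'-one hydrazone | COCOc1cc2c(c(OCOC)c1)CC[C@@]1(CC[C@H]3C(=NN)[C@@H]1C3(C)C)O2 | intermediate
13 | (2R,1'R,5'S)-5,7-bis(methoxymethoxy)-6',6'-dimethylspiro[chromane-2,2'-bicyclo[3.1.1]heptane] | COCOc1cc2c(c(OCOC)c1)CC[C@@]1(CC[C@H]3C[C@@H]1C3(C)C)O2 | intermediate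
14 | N-methoxy-N,3-dimethylbutanamide | CC(C)CC(=O)N(C)OC | starting material
15 | [(2R,1'R,5'S)-5,7-bis(methoxymethoxy)-6',6'-dimethylspiro[chromane-2,2'-bicyclo[3.1.1]heptan]-6-yl]lithium | [Li]c1c(OCOC)cc2c(c1OCOC)CC[C@@]1(CC[C@H]3C[C@@H]1C3(C)C)O2 | intermediate
16 | lithium 1-[(2R,1'R,5'S)-5,7-bis(methoxymethoxy)-6',6'-dimethylspiro[chromane-2,2'-bicyclo[3.1.1]heptan]-6-yl]-1-[methoxy(methyl)amino]-3-methylbutan-1-olate (carbinol carbon unassigned) | CC(C)CC(O[Li])(N(C)OC)c1c(OCOC)cc2c(c1OCOC)CC[C@@]1(CC[C@H]3C[C@@H]1C3(C)C)O2 | intermediate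
17 | 1-[(2R,1'R,5'S)-5,7-bis(methoxymethoxy)-6',6'-dimethylspiro[chromane-2,2'-bicyclo[3.1.1]heptan]-6-yl]-3-methylbutan-1-one | CC(C)CC(=O)c1c(OCOC)cc2c(c1OCOC)CC[C@@]1(CC[C@H]3C[C@@H]1C3(C)C)O2 | intermediate
18 | 1-[(2R,1'R,5'S)-5,7-dihydroxy-6',6'-dimethylspiro[chromane-2,2'-bicyclo[3.1.1]heptan]-6-yl]-3-methylbutan-1-one | CC(C)CC(=O)c1c(O)cc2c(c1O)CC[C@@]1(CC[C@H]3C[C@@H]1C3(C)C)O2 | intermediate
19 | 1-[(2R,1'R,5'S)-8-[chloro(methoxy)methyl]-5,7-dihydroxy-6',6'-dimethylspiro[chromane-2,2'-bicyclo[3.1.1]heptan]-6-yl]-3-methylbutan-1-one (CHCl carbon unassigned) | CC(C)CC(=O)c1c(O)c(C(Cl)OC)c2c(c1O)CC[C@@]1(CC[C@H]3C[C@@H]1C3(C)C)O2 | intermediate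
20 | euglobal G3 [(2R,1'R,5'S)-5,7-dihydroxy-6',6'-dimethyl-6-(3-methylbutanoyl)spiro[chromane-2,2'-bicyclo[3.1.1]heptane]-8-carbaldehyde] | CC(C)CC(=O)c1c(O)c(C=O)c2c(c1O)CC[C@@]1(CC[C@H]3C[C@@H]1C3(C)C)O2 | target

**Count**

Total steps: 11. Longest linear sequence: 11 steps (1 to 20).

**Steps most likely to fail**

Step 7. The two chair-like transition states may be populated to a similar extent, so that the CMe2 bridge is delivered syn to O1 about as readily as anti. The unactivated aldoketene may also dimerise faster than it cyclises, and the base may open the chroman by β-elimination of the aryloxide from the activated acid. The fallback gives up building the pinane and takes it from the chiral pool. It sets out from aldehyde 2: NaBH4 in MeOH at 0 °C should give 2-(hydroxymethyl)-3,5-bis(methoxymethoxy)phenol F1. Heating F1 with an excess of commercial (1S,5S)-(−)-β-pinene (C=C1CC[C@H]2C[C@@H]1C2(C)C) at about 170 °C in a sealed tube should expel water to form the o-quinone methide 3,5-bis(methoxymethoxy)-6-methylidenecyclohexa-2,4-dien-1-one F2, which is not isolated. F2 is expected to add to the exocyclic alkene in an inverse-demand hetero-Diels–Alder reaction, with oxygen bonding to the disubstituted carbon from the face remote from the CMe2 bridge, which fixes C2, C1' and C5' as in the target. The fallback comes back to the route at 13, before step 9.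

Step 5. The alkylpalladium formed on oxypalladation may insert the pendant trisubstituted alkene instead of CO, or the larger alkenyl substituent may weaken the facial discrimination exerted by the ligand. The fallback closes the chroman without palladium and separates the enantiomers. It sets out from ketone 5: Horner–Wadsworth–Emmons olefination (trimethyl phosphonoacetate, NaH, THF, reflux) should give methyl 5-[2-hydroxy-4,6-bis(methoxymethoxy)phenyl]-3-(4-methylpent-3-enyl)pent-2-enoate F3 as an E/Z mixture. With catalytic KOtBu in THF both isomers should close by 6-exo-trig oxa-Michael addition of the phenoxide to racemic methyl 2-[5,7-bis(methoxymethoxy)-2-(4-methylpent-3-enyl)chroman-2-yl]acetate F4. Preparative chromatography on a chiral stationary phase then supplies the (R)-enantiomer, which is 7, and the route is rejoined before step 6.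

Step 8. Hydrazone formation at the hindered cyclobutanone may be slow, so that hydroxide-induced cleavage of the strained ring (Haller–Bauer type) or thermal degradation competes at 200 °C. The fallback is a radical deoxygenation under nearly neutral conditions, setting out from 11. NaBH4 (MeOH, 0 °C) should give (2R,1'S,5'R)-5,7-bis(methoxymethoxy)-6',6'-dimethylspiro[chromane-2,2'-bicyclo[3.1.1]heptan]-7'-ol F5 (either C7' epimer serves). NaH, CS2 and MeI in THF should convert it into the S-methyl xanthate O-[(2R,1'S,5'R)-5,7-bis(methoxymethoxy)-6',6'-dimethylspiro[chromane-2,2'-bicyclo[3.1.1]heptan]-7'-yl] S-methyl carbonodithioate F6. Bu3SnH with AIBN in refluxing toluene (Barton–McCombie deoxygenation) should then give 13, where the route is rejoined. The secondary cyclobutyl radical should be reduced before it can open, because the ring C–C bonds β to it lie almost orthogonal to the singly occupied orbital.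

**Further compounds**

F1 | step 7 | 2-(hydroxymethyl)-3,5-bis(methoxymethoxy)phenol | COCOc1cc(O)c(CO)c(OCOC)c1
F2 | step 7 | 3,5-bis(methoxymethoxy)-6-methylidenecyclohexa-2,4-dien-1-one | O=C1C=C(OCOC)C=C(OCOC)C1=C
F3 | step 5 | methyl 5-[2-hydroxy-4,6-bis(methoxymethoxy)phenyl]-3-(4-methylpent-3-enyl)pent-2-enoate (E/Z mixture) | COCOc1cc(O)c(CCC(=CC(=O)OC)CCC=C(C)C)c(OCOC)c1
F4 | step 5 | racemic methyl 2-[5,7-bis(methoxymethoxy)-2-(4-methylpent-3-enyl)chroman-2-yl]acetate | COCOc1cc2c(c(OCOC)c1)CCC(CC(=O)OC)(CCC=C(C)C)O2
F5 | step 8 | (2R,1'S,5'R)-5,7-bis(methoxymethoxy)-6',6'-dimethylspiro[chromane-2,2'-bicyclo[3.1.1]heptan]-7'-ol (C7' unassigned) | COCOc1cc2c(c(OCOC)c1)CC[C@@]1(CC[C@H]3C(O)[C@@H]1C3(C)C)O2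
F6 | step 8 | O-[(2R,1'S,5'R)-5,7-bis(methoxymethoxy)-6',6'-dimethylspiro[chromane-2,2'-bicyclo[3.1.1]heptan]-7'-yl] S-methyl carbonodithioate (C7' unassigned) | COCOc1cc2c(c(OCOC)c1)CC[C@@]1(CC[C@H]3C(OC(=S)SC)[C@@H]1C3(C)C)O2
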